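The cyclohexane ring (C1 bearing the angelate, C2 the side chain, C4 the free hydroxyl, C5 the methyl) is read as two head-to-tail O–C–C–CH2 units, C1–C2–C3 and C4–C5–C6. Its 1,4-dioxygenation makes both ring-closing bonds, C3–C4 and C6–C1, unions of like (electrophilic) polarity. Both are formed in one SmI2 operation from a hemiacetal methacrylate of an iodomethyl lactol: the alkyl iodide becomes an organosamarium that takes the methacryloyl group from oxygen to carbon (C3–C4), which unmasks the C1 aldehyde, whose ketyl closes onto the enone terminus (C6–C1). The precursor is a tetrahydropyran, cut from a δ-lactone that also fixes C2 and the side-chain stereocentres.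

Key step: step 8

Remark: lactol 10 and ester 12 are carried as mixtures of anomers (anomeric centre left undefined in their SMILES); this centre becomes the planar aldehyde carbon in step 8.

Step 1
Reactants: 1 (3R)-5-methoxy-3-methyl-5-oxopentanoic acid [(R)-3-methylglutaric acid monomethyl ester]
Product: 2 methyl (3S)-5-chloro-3-methyl-5-oxopentanoate
Conditions: (COCl)2 (1.2 equiv), DMF (cat.), CH2Cl2, 0 °C to rt
Reagents that add atoms: oxalyl chloride, O=C(Cl)C(Cl)=O
Why: Acid chloride formation through the Vilsmeier-type chloroiminium species leaves the methyl ester and the methyl-bearing stereocentre untouched (the descriptor changes only because of the priority rules).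

Step 2
Reactants: 2 methyl (3S)-5-chloro-3-methyl-5-oxopentanoate; 3 (2-methylprop-1-en-1-yl)magnesium bromide
Product: 4 methyl (3R)-3,7-dimethyl-5-oxooct-6-enoate
Conditions: 3 (1.05 equiv), CuI (10 mol %), THF, −78 °C
Reagents that add atoms: none
Why: Copper-catalysed acylation of the alkenyl Grignard reagent by the acid chloride should stop at the enone, because the organocopper species does not add to ketones or esters at −78 °C.

Step 3
Reactants: 4 methyl (3R)-3,7-dimethyl-5-oxooct-6-enoate
Product: 6 (4R,6R)-4-methyl-6-(2-methylprop-1-en-1-yl)oxan-2-one, via hydroxy ester 5 (not isolated)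
Conditions: (S)-2-methyl-CBS-oxazaborolidine (0.2 equiv), catecholborane (1.5 equiv), toluene, −78 °C; aqueous work-up; then DBU (0.1 equiv), 4 Å sieves, toluene, 60 °C
Reagents that add atoms: none
Why: Corey–Bakshi–Shibata reduction in which the alkenyl group acts as the large substituent, so the (S)-catalyst should deliver hydride under catalyst control to give the (5R)-carbinol, and base-catalysed lactonisation then gives the 4,6-cis δ-lactone.

Step 4
Reactants: 6 (4R,6R)-4-methyl-6-(2-methylprop-1-en-1-yl)oxan-2-one
Product: 8 (3R,4R,6R)-3-(hydroxymethyl)-4-methyl-6-(2-methylprop-1-en-1-yl)oxan-2-one, via lithium enolate 7 (not isolated)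
Conditions: LiN(iPr)2 (1.1 equiv), THF, −78 °C; CH2O (gas, from cracked paraformaldehyde), −78 to −40 °C; aq. NH4Cl
Reagents that add atoms: formaldehyde, C=O
Why: Aldol addition of the lactone enolate to monomeric formaldehyde, the electrophile entering anti to the neighbouring C4 methyl group to give the 3,4-trans isomer, which is also the all-equatorial thermodynamic one; this sets the future ring carbon C2 of the target relative to the side chain.

Step 5
Reactants: 8 (3R,4R,6R)-3-(hydroxymethyl)-4-methyl-6-(2-methylprop-1-en-1-yl)oxan-2-one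
Product: 9 (3S,4R,6R)-3-(iodomethyl)-4-methyl-6-(2-methylprop-1-en-1-yl)oxan-2-one
Conditions: I2, PPh3, imidazole, CH2Cl2, 0 °C to rt
Reagents that add atoms: iodine, II
Why: Appel-type iodination of the primary alcohol by SN2 displacement of the alkoxyphosphonium ion touches no stereocentre (descriptor change by priority only).

Step 6
Reactants: 9 (3S,4R,6R)-3-(iodomethyl)-4-methyl-6-(2-methylprop-1-en-1-yl)oxan-2-one
Product: 10 (3S,4R,6R)-3-(iodomethyl)-4-methyl-6-(2-methylprop-1-en-1-yl)oxan-2-ol (both anomers)
Conditions: iBu2AlH (1.1 equiv), CH2Cl2, −78 °C; aq. KNaC4H4O6 (potassium sodium tartrate)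
Reagents that add atoms: none
Why: Partial reduction of the lactone stops at the stable aluminium lactolate at −78 °C and gives the lactol on work-up, the alkyl iodide and the alkene being inert.

Step 7
Reactants: 10 (3S,4R,6R)-3-(iodomethyl)-4-methyl-6-(2-methylprop-1-en-1-yl)oxan-2-ol; 11 2-methylprop-2-enoyl chloride (methacryloyl chloride)
Product: 12 (3S,4R,6R)-3-(iodomethyl)-4-methyl-6-(2-methylprop-1-en-1-yl)oxan-2-yl 2-methylprop-2-enoate (both anomers)
Conditions: 11 (1.3 equiv), Et3N, DMAP (cat.), CH2Cl2, −20 to 0 °C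
Reagents that add atoms: none
Why: DMAP-catalysed O-acylation of the anomeric hydroxyl hangs the three-carbon methacryloyl unit on the lactol oxygen as a hemiacetal ester, two atoms away from the iodomethyl carbon; either anomer serves in step 8.

Step 8
Reactants: 12 (3S,4R,6R)-3-(iodomethyl)-4-methyl-6-(2-methylprop-1-en-1-yl)oxan-2-yl 2-methylprop-2-enoate
Product: 15 (2S,4R,5S)-4-hydroxy-5-[(2R,4R)-4-hydroxy-6-methylhept-5-en-2-yl]-2-methylcyclohexan-1-one, via keto aldehyde 13 (not isolated), via C-2 epimer mixture 14 (not isolated)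
Conditions: SmI2 (5 equiv, 0.1 M), NiI2 (2 mol %), THF, −20 °C to rt; aq. NH4Cl; then K2CO3, MeOH, rt
Reagents that add atoms: none
Why: SmI2 with catalytic NiI2 turns the primary iodide of 12 into an alkylsamarium, which adds to the neighbouring hemiacetal ester carbonyl through a five-membered tetrahedral intermediate; its collapse moves the methacryloyl group from oxygen to carbon (first new bond, C1–C6 of cyclohexanone 15 = C4–C3 of the target) and releases a lactolate that opens to aldehyde 13, whose samarium ketyl adds to the CH2 terminus of the new isopropenyl ketone (second new bond, C3–C4 of 15 = C6–C1 of the target), the α-keto radical being reduced to a samarium enolate that protects the ketone until work-up. The closest known chemistry is the sequenced SmI2 intramolecular nucleophilic acyl substitution followed by ketyl–olefin coupling, used here with oxygen-to-carbon acyl transfer and an enone acceptor. The cyclohexane closes in a 6-endo-trig mode with the acceptor carbonyl inside the ring, attack at the unsubstituted β-carbon being favoured over 5-exo attack at the substituted α-carbon on polar and steric grounds. The new carbinol centre C4 of 15 should be set in a chair-like transition state with the C5 side chain and the bulky samarium-bound oxygen both equatorial (4,5-trans); C2 is set afterwards by base equilibration of the α-methyl ketone to the equatorial methyl (14 to 15), and C5 and the side-chain centres are carried through unchanged. The step needs the iodide to be activated before the methacrylate or the enone is reduced, which the HMPA-free SmI2/NiI2 conditions and the fact that the aldehyde is unmasked only by the acyl transfer should secure.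

Step 9
Reactants: 15 (2S,4R,5S)-4-hydroxy-5-[(2R,4R)-4-hydroxy-6-methylhept-5-en-2-yl]-2-methylcyclohexan-1-one
Product: 16 (2R,4R)-2-[(1S,2R,4S)-2-hydroxy-4-methyl-5-oxocyclohexyl]-6-methylhept-5-en-4-yl acetate
Conditions: Ac2O (1.1 equiv), pyridine, CH2Cl2, −20 °C
Reagents that add atoms: acetic anhydride, CC(=O)OC(C)=O
Why: Kinetically selective acetylation, in which the acyclic allylic hydroxyl should react faster than the ring hydroxyl, which sits next to the branched side-chain carbon in a menthol-like environment.

Step 10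
Reactants: 16 (2R,4R)-2-[(1S,2R,4S)-2-hydroxy-4-methyl-5-oxocyclohexyl]-6-methylhept-5-en-4-yl acetate; 17 (2Z)-2-methylbut-2-enoic acid (angelic acid)
Product: 19 (1R,2S,5S)-2-[(2R,4R)-4-(acetyloxy)-6-methylhept-5-en-2-yl]-5-methyl-4-oxocyclohexyl (2Z)-2-methylbut-2-enoate, via mixed anhydride 18 (not isolated)
Conditions: 17, 2,4,6-trichlorobenzoyl chloride, Et3N, toluene, rt; then 16, toluene, 80 °C (no DMAP)
Reagents that add atoms: none
Why: Yamaguchi esterification through the mixed 2,4,6-trichlorobenzoic anhydride without a nucleophilic catalyst, conditions under which the (Z)-enoyl group should be transferred to the remaining hydroxyl with retention at carbon and without Z-to-E isomerisation.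

Step 11
Reactants: 19 (1R,2S,5S)-2-[(2R,4R)-4-(acetyloxy)-6-methylhept-5-en-2-yl]-5-methyl-4-oxocyclohexyl (2Z)-2-methylbut-2-enoate
Product: 20 (1R,2S,4R,5S)-2-[(2R,4R)-4-(acetyloxy)-6-methylhept-5-en-2-yl]-4-hydroxy-5-methylcyclohexyl (2Z)-2-methylbut-2-enoate (CNP0237033.1)
Conditions: LiBH(s-Bu)3 (1.1 equiv), THF, −78 °C; aq. NH4Cl
Reagents that add atoms: none
Why: Ketone reduction by the bulky trialkylborohydride, with equatorial hydride delivery giving the axial alcohol cis to the adjacent equatorial methyl (4R); at −78 °C the acetate and the hindered trisubstituted enoate should not be reduced.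

Compound list
1 | (3R)-5-methoxy-3-methyl-5-oxopentanoic acid | COC(=O)C[C@H](C)CC(=O)O | starting material
2 | methyl (3S)-5-chloro-3-methyl-5-oxopentanoate | COC(=O)C[C@H](C)CC(=O)Cl | intermediate
3 | (2-methylprop-1-en-1-yl)magnesium bromide | CC(C)=C[Mg]Br | starting material
4 | methyl (3R)-3,7-dimethyl-5-oxooct-6-enoate | COC(=O)C[C@H](C)CC(=O)C=C(C)C | intermediate
5 | methyl (3R,5R)-5-hydroxy-3,7-dimethyloct-6-enoate | COC(=O)C[C@H](C)C[C@@H](O)C=C(C)C | intermediate (not isolated)
6 | (4R,6R)-4-methyl-6-(2-methylprop-1-en-1-yl)oxan-2-one | O=C1C[C@H](C)C[C@H](C=C(C)C)O1 | intermediate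
7 | lithium (4R,6R)-4-methyl-6-(2-methylprop-1-en-1-yl)-5,6-dihydro-4H-pyran-2-olate | [Li+].[O-]C1=C[C@H](C)C[C@H](C=C(C)C)O1 | intermediate (not isolated)
8 | (3R,4R,6R)-3-(hydroxymethyl)-4-methyl-6-(2-methylprop-1-en-1-yl)oxan-2-one | O=C1[C@@H](CO)[C@H](C)C[C@H](C=C(C)C)O1 | intermediate
9 | (3S,4R,6R)-3-(iodomethyl)-4-methyl-6-(2-methylprop-1-en-1-yl)oxan-2-one | O=C1[C@@H](CI)[C@H](C)C[C@H](C=C(C)C)O1 | intermediate
10 | (3S,4R,6R)-3-(iodomethyl)-4-methyl-6-(2-methylprop-1-en-1-yl)oxan-2-ol, both anomers | OC1[C@@H](CI)[C@H](C)C[C@H](C=C(C)C)O1 | intermediate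
11 | 2-methylprop-2-enoyl chloride | CC(=C)C(=O)Cl | starting material
12 | (3S,4R,6R)-3-(iodomethyl)-4-methyl-6-(2-methylprop-1-en-1-yl)oxan-2-yl 2-methylprop-2-enoate, both anomers | CC(=C)C(=O)OC1[C@@H](CI)[C@H](C)C[C@H](C=C(C)C)O1 | intermediate
13 | (2S,3R,5R)-5-hydroxy-3,7-dimethyl-2-(3-methyl-2-oxobut-3-en-1-yl)oct-6-enal (present as its samarium alkoxide) | O=C[C@@H](CC(=O)C(C)=C)[C@H](C)C[C@@H](O)C=C(C)C | intermediate (not isolated)
14 | (4R,5S)-4-hydroxy-5-[(2R,4R)-4-hydroxy-6-methylhept-5-en-2-yl]-2-methylcyclohexan-1-one, mixture of C-2 epimers | O[C@@H]1CC(C)C(=O)C[C@H]1[C@H](C)C[C@@H](O)C=C(C)C | intermediate (not isolated)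
15 | (2S,4R,5S)-4-hydroxy-5-[(2R,4R)-4-hydroxy-6-methylhept-5-en-2-yl]-2-methylcyclohexan-1-one | O[C@@H]1C[C@H](C)C(=O)C[C@H]1[C@H](C)C[C@@H](O)C=C(C)C | intermediate
16 | (2R,4R)-2-[(1S,2R,4S)-2-hydroxy-4-methyl-5-oxocyclohexyl]-6-methylhept-5-en-4-yl acetate | O[C@@H]1C[C@H](C)C(=O)C[C@H]1[C@H](C)C[C@H](C=C(C)C)OC(C)=O | intermediate
17 | (2Z)-2-methylbut-2-enoic acid | C/C=C(/C)C(=O)O | starting material
18 | (2Z)-2-methylbut-2-enoic 2,4,6-trichlorobenzoic anhydride | C/C=C(/C)C(=O)OC(=O)c1c(Cl)cc(Cl)cc1Cl | intermediate (not isolated)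
19 | (1R,2S,5S)-2-[(2R,4R)-4-(acetyloxy)-6-methylhept-5-en-2-yl]-5-methyl-4-oxocyclohexyl (2Z)-2-methylbut-2-enoate | C/C=C(/C)C(=O)O[C@@H]1C[C@H](C)C(=O)C[C@H]1[C@H](C)C[C@H](C=C(C)C)OC(C)=O | intermediate
20 | (1R,2S,4R,5S)-2-[(2R,4R)-4-(acetyloxy)-6-methylhept-5-en-2-yl]-4-hydroxy-5-methylcyclohexyl (2Z)-2-methylbut-2-enoate | C/C=C(/C)C(=O)O[C@@H]1C[C@H](C)[C@H](O)C[C@H]1[C@H](C)C[C@H](C=C(C)C)OC(C)=O | target

Total step count: 11. Longest linear sequence: 11 steps (from 1).

Steps most likely to fail

Step 8. The methacrylate may be reduced by single-electron transfer before the iodide is converted into the organosamarium, or the samarium hemiketalate may persist so that the aldehyde is not released and the sequence stops after the acyl transfer. The fallback separates the two events and makes the first one anionic. It sets out from 12: iodine–lithium exchange (t-BuLi, 2.1 equiv, Et2O–pentane, −100 °C) triggers the same oxygen-to-carbon acyl shift and should give, after aqueous work-up, keto lactol F1. F1 is then closed in a separate reductive aldehyde–enone cyclisation through its open-chain aldehyde form (SmI2, t-BuOH, THF, 0 °C), where the facial selectivity of the ring closure can be tuned on its own. Equilibration with K2CO3/MeOH as in the route returns to 15.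

Step 9. Discrimination between the two secondary hydroxyls may be poor, giving ring acetate and diacetate. The fallback replaces the direct selective acylation by a protect–acylate–deprotect sequence with a bulkier electrophile. It sets out from 15: TBSCl, imidazole, DMF, 0 °C should silylate only the side-chain hydroxyl to give silyl ether F2. Angeloylation of the ring hydroxyl under the conditions of step 10 gives keto angelate silyl ether F3. HF·pyridine in THF frees the side-chain hydroxyl to give hydroxy keto angelate F4, and Ac2O, pyridine, DMAP returns to 19.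

Step 10. Acylation of the hindered ring hydroxyl may be slow, and the angeloyl group may isomerise from Z to E under the forcing conditions. The fallback builds the Z-enoate on the substrate instead of transferring it. It sets out from 16: esterification with 2-[bis(2,2,2-trifluoroethoxy)phosphoryl]propanoic acid (DCC, DMAP, CH2Cl2) gives phosphonate ester F5. A Still–Gennari olefination with acetaldehyde (KN(SiMe3)2, 18-crown-6, THF, −78 °C) should then give the Z-enoate directly and returns to 19.

Further compounds
F1 | step 8 | 1-[(3S,4R,6R)-2-hydroxy-4-methyl-6-(2-methylprop-1-en-1-yl)oxan-3-yl]-3-methylbut-3-en-2-one (both anomers) | OC1[C@@H](CC(=O)C(C)=C)[C@H](C)C[C@H](C=C(C)C)O1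
F2 | step 9 | (2S,4R,5S)-5-[(2R,4R)-4-{[tert-butyl(dimethyl)silyl]oxy}-6-methylhept-5-en-2-yl]-4-hydroxy-2-methylcyclohexan-1-one | O[C@@H]1C[C@H](C)C(=O)C[C@H]1[C@H](C)C[C@H](C=C(C)C)O[Si](C)(C)C(C)(C)C
F3 | step 9 | (1R,2S,5S)-2-[(2R,4R)-4-{[tert-butyl(dimethyl)silyl]oxy}-6-methylhept-5-en-2-yl]-5-methyl-4-oxocyclohexyl (2Z)-2-methylbut-2-enoate | C/C=C(/C)C(=O)O[C@@H]1C[C@H](C)C(=O)C[C@H]1[C@H](C)C[C@H](C=C(C)C)O[Si](C)(C)C(C)(C)C
F4 | step 9 | (1R,2S,5S)-2-[(2R,4R)-4-hydroxy-6-methylhept-5-en-2-yl]-5-methyl-4-oxocyclohexyl (2Z)-2-methylbut-2-enoate | C/C=C(/C)C(=O)O[C@@H]1C[C@H](C)C(=O)C[C@H]1[C@H](C)C[C@@H](O)C=C(C)C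
F5 | step 10 | (1R,2S,5S)-2-[(2R,4R)-4-(acetyloxy)-6-methylhept-5-en-2-yl]-5-methyl-4-oxocyclohexyl 2-[bis(2,2,2-trifluoroethoxy)phosphoryl]propanoate (both epimers at the phosphonate carbon) | CC(C(=O)O[C@@H]1C[C@H](C)C(=O)C[C@H]1[C@H](C)C[C@H](C=C(C)C)OC(C)=O)P(=O)(OCC(F)(F)F)OCC(F)(F)F
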